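Numbering: isochromane (C1, O2, C3, C4, C4a, C5–C8, C8a); unprimed = quinone-methide half, primed = lactone half, C9 = bridging CH2.
Feature: both halves have the same 3,4,5-trimethyl-6,8-dioxygenated isochromane skeleton and the same 3R,4S pair, and they differ only in the oxidation level of C1. Each C3/C4 pair is what backside opening of meso cis-2,3-epoxybutane at one of its two enantiotopic carbons delivers.
Cuts: the quinone methide goes back to a C1 lactol and this to a C2-symmetric bis-lactone. Then follow O2–C1/O2'–C1' (lactones to hydroxy amides), C4–C4a/C4'–C4a' (twofold epoxide opening), C1–C8a/C1'–C8a' (carbamoylation) and C7–C9/C7'–C9 (formate carbon as C9).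
Forward: C9 joins two 2,4-dimethoxytoluene rings, both amides are installed, and both side chains are attached in one operation. Both pyranone rings then close together, and one is reduced and becomes the pyran ring of the quinone methide after demethylation.
Stereochemistry: the threo relation follows from SN2 inversion on the cis epoxide and the absolute sense from a chiral diamine on lithium. Two independent openings push most errors into a separable meso diastereomer.

Key step: step 5

Assumption: the sense of induction of the diamine on this aryllithium cannot be derived with certainty, so (−)-sparteine is written and its commercial antipode replaces it if a trial run favours the 3S,4R series.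
Assumption: the quinone methide is drawn as the 6-hydroxy-8-oxo tautomer of the target structure; it is related to the 8-hydroxy-6-oxo form by a proton shift only and needs no separate control.

Step 1
Reactants: 1 2,4-dimethoxytoluene; 2 ethyl formate
Product: 5 bis(2,6-dimethoxy-3-methylphenyl)methanol, via aryllithium 3 (not isolated), via aryl aldehyde 4 (not isolated)
Conditions: n-BuLi, TMEDA, THF, 0 °C → rt; 2 (0.5 equiv), −78 °C → rt; H2O
Reagents that add atoms: ethyl formate (2), CCOC=O
Why: Directed ortho-metalation takes place at the carbon flanked by both methoxy groups (cooperative 1,3-effect), and the aryllithium then adds twice to the formate ester through aldehyde 4, the standard route to symmetrical diarylcarbinols; no stereocentre arises.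

Step 2
Reactants: 5 bis(2,6-dimethoxy-3-methylphenyl)methanol
Product: 6 bis(2,6-dimethoxy-3-methylphenyl)methane
Conditions: Et3SiH, TFA, CH2Cl2, 0 °C
Reagents that add atoms: none
Why: In this ionic hydrogenation the acid ionises the carbinol to a diarylmethyl cation stabilised by four ortho methoxy groups, and the silane should trap it faster than retro-Friedel–Crafts cleavage can set in.

Step 3
Reactants: 6 bis(2,6-dimethoxy-3-methylphenyl)methane
Product: 7 bis(3-bromo-2,6-dimethoxy-5-methylphenyl)methane
Conditions: NBS (2.05 equiv), MeCN, 0 °C → rt, dark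
Reagents that add atoms: N-bromosuccinimide, O=C1CCC(=O)N1Br
Why: Electrophilic aromatic bromination with NBS in a polar solvent should go to the one ring position that is ortho to one methoxy group and para to the other (the future C8a/C8a'), since the other free C–H is meta to both.

Step 4
Reactants: 7 bis(3-bromo-2,6-dimethoxy-5-methylphenyl)methane; 8 diethylcarbamoyl chloride
Product: 10 3,3'-methylenebis(N,N-diethyl-2,4-dimethoxy-5-methylbenzamide), via dilithio diarylmethane 9 (not isolated)
Conditions: n-BuLi (2.2 equiv), THF, −78 °C; 8 (3 equiv), −78 °C → rt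
Reagents that add atoms: diethylcarbamoyl chloride (8), CCN(CC)C(=O)Cl
Why: Bromine–lithium exchange is far faster at −78 °C than removal of a C9 proton, and acylation of the aryllithium by the carbamoyl chloride is the usual entry to N,N-diethylbenzamides.

Step 5
Reactants: 10 3,3'-methylenebis(N,N-diethyl-2,4-dimethoxy-5-methylbenzamide); 11 cis-2,3-epoxybutane (meso)
Product: 13 C2-symmetric bis(hydroxy amide) 3,3'-methylenebis{N,N-diethyl-6-[(2S,3R)-3-hydroxybutan-2-yl]-2,4-dimethoxy-5-methylbenzamide} (3R,4S,3'R,4'S in isochromane numbering), via dilithiated bis-amide 12 (not isolated)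
Conditions: s-BuLi (2.4 equiv), (−)-sparteine (2.6 equiv), Et2O/PhMe, −78 °C; 11 (6 equiv), then BF3·OEt2 (5 equiv, slow addition), −78 °C; H2O
Reagents that add atoms: cis-2,3-epoxybutane (11), C[C@H]1O[C@H]1C
Why: Proposed new method: the diethylamide steers s-BuLi·(−)-sparteine by complex-induced proximity to its only free ortho carbon (C4a and C4a'), and each diamine-bound aryllithium of 12 then attacks BF3-activated 11 from the rear in an SN2 opening that forms C4–C4a and C4'–C4a' and closes no ring. The closest known reaction types are the opening of epoxides by ortho-lithiated tertiary benzamides on the way to dihydroisocoumarins and the sparteine/BF3-mediated enantioselective opening of meso epoxides by simple aryllithiums; ligand control over an aryllithium that also holds an internal amide chelate, and the twofold version, have not been shown. Inversion at the attacked carbon with retention at the carbinol carbon fixes the threo relation in each arm regardless of the ligand, whereas the absolute configuration (attack at the S carbon of 11, giving 4S/4'S and leaving 3R/3'R) is decided by the chiral diamine on lithium. Amide chelation and diamine binding should be able to coexist, because aryl carbon, amide oxygen and the two nitrogens together fill the four sites of a monomeric lithium, as in the sparteine complexes of carbonyl-chelated organolithiums used in asymmetric deprotonation, and the ether/toluene medium offers no competing donor. Site selectivity comes from the substrate: C4a–H is the sole ring hydrogen and sits next to the directing group, whereas C9–H2 and the C5 methyl are meta to the amide, gain no conjugative help from it, and a C9 anion hemmed in by four ortho methoxy groups cannot flatten against either ring. Because the two openings are independent, most wrong-sense events end up in the meso (3R,4S,3'S,4'R) diastereomer, which is removed after step 6, so that the C2-symmetric product should be enantiomerically richer than a single opening would allow (Horeau principle).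

Step 6
Reactants: 13 C2-symmetric bis(hydroxy amide)
Product: 14 7,7'-methylenebis[(3R,4S)-6,8-dimethoxy-3,4,5-trimethyl-3,4-dihydro-1H-isochromen-1-one]
Conditions: p-TsOH·H2O (3 equiv), PhMe, 110 °C
Reagents that add atoms: none
Why: Acid-promoted intramolecular alcoholysis of an ortho-(2-hydroxyalkyl) tertiary benzamide, the standard close of the metalation route to 3,4-dihydroisocoumarins, forms both lactones by 6-exo-trig attack of the C3 oxygen on C1 without touching the C3–O or C4–C4a bonds, so that 3R,4S is kept, the slowly rotating Ar–CO rotamers of 13 converge, and the meso diastereomer can be removed by crystallisation or chromatography.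

Step 7
Reactants: 14 C2-symmetric bis-lactone
Product: 15 (3R,4S)-7-{[(3R,4S)-1-hydroxy-6,8-dimethoxy-3,4,5-trimethyl-3,4-dihydro-1H-isochromen-7-yl]methyl}-6,8-dimethoxy-3,4,5-trimethyl-3,4-dihydro-1H-isochromen-1-one (both C1 epimers)
Conditions: DIBAL-H (1.0 equiv), CH2Cl2, −78 °C; aq Rochelle salt
Reagents that add atoms: none
Why: In this lactone-to-lactol reduction the aluminium lactolate is stable at −78 °C, and as the two lactones are homotopic and independent, one equivalent of hydride should give a single mono-lactol as the main part of a statistical mixture from which unchanged 14 is recovered; the new C1 centre is an anomeric mixture that disappears in step 8.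

Step 8
Reactants: 15 mono-lactol
Product: 17 dicitrinone G, via tetraphenol lactol 16 (not isolated)
Conditions: BBr3 (10 equiv), CH2Cl2, −78 → 0 °C; H2O, 0 °C
Reagents that add atoms: none
Why: Boron tribromide ether cleavage frees the four phenols, and the 1-hydroxyisochroman 16 with free 6- and 8-hydroxyls (the hydrate form familiar from citrinin-type quinone methides) should lose water on work-up through its resonance-stabilised O2=C1 oxocarbenium ion, while the lactone and the four C3/C4 centres take no part and are kept.

Compound list
1 | 2,4-dimethoxytoluene | COc1ccc(C)c(OC)c1 | starting material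
2 | ethyl formate | CCOC=O | starting material
3 | (2,6-dimethoxy-3-methylphenyl)lithium (not isolated) | [Li]c1c(OC)ccc(C)c1OC | intermediate
4 | 2,6-dimethoxy-3-methylbenzaldehyde (not isolated) | O=Cc1c(OC)ccc(C)c1OC | intermediate
5 | bis(2,6-dimethoxy-3-methylphenyl)methanol | OC(c1c(OC)ccc(C)c1OC)c1c(OC)ccc(C)c1OC | intermediate
6 | bis(2,6-dimethoxy-3-methylphenyl)methane | COc1ccc(C)c(OC)c1Cc1c(OC)ccc(C)c1OC | intermediate
7 | bis(3-bromo-2,6-dimethoxy-5-methylphenyl)methane | COc1c(Br)cc(C)c(OC)c1Cc1c(OC)c(Br)cc(C)c1OC | intermediate
8 | diethylcarbamoyl chloride | CCN(CC)C(=O)Cl | starting material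
9 | bis(3-lithio-2,6-dimethoxy-5-methylphenyl)methane (not isolated) | COc1c([Li])cc(C)c(OC)c1Cc1c(OC)c([Li])cc(C)c1OC | intermediate
10 | 3,3'-methylenebis(N,N-diethyl-2,4-dimethoxy-5-methylbenzamide) | CCN(CC)C(=O)c1cc(C)c(OC)c(Cc2c(OC)c(C)cc(C(=O)N(CC)CC)c2OC)c1OC | intermediate
11 | cis-2,3-epoxybutane (meso, 2R,3S) | C[C@H]1O[C@H]1C | starting material
12 | 6,6'-dilithio derivative of 10, sparteine-bound (C4a/C4a' lithiated; not isolated) | CCN(CC)C(=O)c1c([Li])c(C)c(OC)c(Cc2c(OC)c(C)c([Li])c(C(=O)N(CC)CC)c2OC)c1OC | intermediate
13 | 3,3'-methylenebis{N,N-diethyl-6-[(2S,3R)-3-hydroxybutan-2-yl]-2,4-dimethoxy-5-methylbenzamide} | CCN(CC)C(=O)c1c([C@H](C)[C@@H](C)O)c(C)c(OC)c(Cc2c(OC)c(C)c([C@H](C)[C@@H](C)O)c(C(=O)N(CC)CC)c2OC)c1OC | intermediate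
14 | 7,7'-methylenebis[(3R,4S)-6,8-dimethoxy-3,4,5-trimethyl-3,4-dihydro-1H-isochromen-1-one] | C(c1c(OC)c(C)c2c(c1OC)C(=O)O[C@H](C)[C@H]2C)c1c(OC)c(C)c2c(c1OC)C(=O)O[C@H](C)[C@H]2C | intermediate
15 | mono-lactol of 14 (3R,4S,3'R,4'S; C1 epimers) | C(c1c(OC)c(C)c2c(c1OC)C(O)O[C@H](C)[C@H]2C)c1c(OC)c(C)c2c(c1OC)C(=O)O[C@H](C)[C@H]2C | intermediate
16 | 6,8,6',8'-tetraphenol of 15 (hydrate of the target; not isolated) | C(c1c(O)c(C)c2c(c1O)C(O)O[C@H](C)[C@H]2C)c1c(O)c(C)c2c(c1O)C(=O)O[C@H](C)[C@H]2C | intermediate
17 | dicitrinone G (3R,4S,3'R,4'S) | CC1=C2C(=CO[C@H](C)[C@H]2C)C(=O)C(Cc2c(O)c(C)c3c(c2O)C(=O)O[C@H](C)[C@H]3C)=C1O | target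

Total step count: 8. Longest linear sequence: 8 steps (1 → 17).

Steps most likely to fail

Step 5. Discrimination between the enantiotopic epoxide carbons may collapse if the amide chelate or the boron Lewis acid pulls the diamine off lithium. The doubly ortho-flanked aryllithium may also attack the 2,3-disubstituted epoxide so slowly that proton transfer from C9 and Lewis-acid rearrangement of the epoxide gain ground. The fallback uses known chemistry and takes the absolute configuration from the chiral pool instead of from desymmetrisation. It sets out from 10, which is lithiated to 12 with s-BuLi/TMEDA in THF at −78 °C. With BF3·OEt2, 12 opens enantiopure (2S,3S)-2,3-epoxybutane (C[C@@H]1O[C@H]1C) with inversion to the erythro (3S,4S,3'S,4'S) bis(hydroxy amide) F1. A twofold Mitsunobu reaction (4-nitrobenzoic acid, PPh3, DIAD) inverts C3 and C3' and gives the (3R,4S,3'R,4'S) bis(4-nitrobenzoate) F2. Methanolysis (K2CO3, MeOH) brings the sequence back to the route at 13.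

Step 8. Bromide may attack C3 of the O2=C1 oxocarbenium ion, which would open the ring and erode the C3 configuration. Strong acid may cleave the C7–C9 bond of the freed bis-resorcinol, and the flanked methyl ethers may cleave only in part. The fallback moves the harsh demethylation ahead of the reduction and ends with a mild acid-labile group. It sets out from 14, which BBr3 converts to the tetraphenol bis-lactone F3. MOMCl/NaH in DMF gives the tetrakis(methoxymethyl) bis-lactone F4, and one equivalent of DIBAL-H at −78 °C gives the tetrakis(methoxymethyl) mono-lactol F5. Aqueous HCl in THF removes the acetals and comes back to the route at 16, which loses water to 17 in the same medium.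

Step 7. The equal and independent reactivity of the two lactones holds the mono-lactol to its statistical share. Sluggish hydride addition to the electron-rich, methoxy-flanked carbonyl may also force a higher temperature, at which the aluminium lactolate collapses and over-reduction to ring-opened diol sets in. The fallback moves the differentiation of the two ends to the lactonisation and makes the reduction chemoselective. It sets out from 13, and p-TsOH treatment stopped at partial conversion gives the mono-lactone mono(hydroxy amide) F6. F6 differs from 13 and 14 by one polar amide group and should therefore separate easily, and recovered 13 is resubmitted. Schwartz reagent (Cp2Zr(H)Cl, THF, rt) then reduces the remaining tertiary amide to the aldehyde oxidation level in the presence of the lactone and cannot overshoot. With the neighbouring C3 hydroxyl this level appears directly as the lactol, so the sequence rejoins the route at 15.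

Further compounds
F1 | step 5 | 3,3'-methylenebis{N,N-diethyl-6-[(2S,3S)-3-hydroxybutan-2-yl]-2,4-dimethoxy-5-methylbenzamide} | CCN(CC)C(=O)c1c([C@H](C)[C@H](C)O)c(C)c(OC)c(Cc2c(OC)c(C)c([C@H](C)[C@H](C)O)c(C(=O)N(CC)CC)c2OC)c1OC
F2 | step 5 | bis(4-nitrobenzoate) of 13 (3R,4S,3'R,4'S) | CCN(CC)C(=O)c1c([C@H](C)[C@@H](C)OC(=O)c3ccc(cc3)[N+](=O)[O-])c(C)c(OC)c(Cc2c(OC)c(C)c([C@H](C)[C@@H](C)OC(=O)c3ccc(cc3)[N+](=O)[O-])c(C(=O)N(CC)CC)c2OC)c1OC
F3 | step 8 | 7,7'-methylenebis[(3R,4S)-6,8-dihydroxy-3,4,5-trimethyl-3,4-dihydro-1H-isochromen-1-one] | C(c1c(O)c(C)c2c(c1O)C(=O)O[C@H](C)[C@H]2C)c1c(O)c(C)c2c(c1O)C(=O)O[C@H](C)[C@H]2C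
F4 | step 8 | 7,7'-methylenebis[(3R,4S)-6,8-bis(methoxymethoxy)-3,4,5-trimethyl-3,4-dihydro-1H-isochromen-1-one] | C(c1c(OCOC)c(C)c2c(c1OCOC)C(=O)O[C@H](C)[C@H]2C)c1c(OCOC)c(C)c2c(c1OCOC)C(=O)O[C@H](C)[C@H]2C
F5 | step 8 | mono-lactol of F4 (3R,4S,3'R,4'S; C1 epimers) | C(c1c(OCOC)c(C)c2c(c1OCOC)C(O)O[C@H](C)[C@H]2C)c1c(OCOC)c(C)c2c(c1OCOC)C(=O)O[C@H](C)[C@H]2C
F6 | step 7 | N,N-diethyl-3-{[(3R,4S)-6,8-dimethoxy-3,4,5-trimethyl-1-oxo-3,4-dihydro-1H-isochromen-7-yl]methyl}-6-[(2S,3R)-3-hydroxybutan-2-yl]-2,4-dimethoxy-5-methylbenzamide | CCN(CC)C(=O)c1c([C@H](C)[C@@H](C)O)c(C)c(OC)c(Cc2c(OC)c(C)c3c(c2OC)C(=O)O[C@H](C)[C@H]3C)c1OC
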